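**Retrosynthetic overview**

1. The target is 9α-benzoyloxy-3β-hydroxylabda-7,13E-dien-15-oic acid. The C13=C14 enoate is cut back to a C13 methyl ketone (Horner–Wadsworth–Emmons), and ring B is opened at C7=C8 (ring-closing metathesis of a C5 allyl group with a C9 isopropenyl group).
2. The C9 carbinol is cut at C8–C9: isopropenyl addition to a C9 ketone that hangs on the quaternary C10 of a ring-A cyclohexanone.
3. Ring A is cut at C1–C2 and C9–C10 together: an intramolecular de Mayo reaction of an acyclic β-diketone (C3 and C9 carbonyls flanking C2) with the isopropenyl group (C10=C1) on C5, followed by retro-aldol cleavage of C2–C9 in the cyclobutanol.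
4. The enabling feature is the 1,5-dioxygen pattern O–C3–C2–C1–C10–C9–O, which links the hydroxyl carbon of ring A to the benzoate-bearing C9 through quaternary C10; the gem-dimethyl C4 leaves C2 as the only acidic position next to C3.
5. The one preset stereocentre (C5) comes from a rhodium/BINAP conjugate addition to 5,6-dihydro-2H-pyran-2-one; the rings form in the order A (step 7), then B (step 12).

Key step: step 7

Remark: atom labels C1–C17 in the explanations are the labdane positions of the target (ring A: C1–C5 and C10; ring B: C5–C10); the (S)-BINAP/rhodium catalyst is assumed to add to the lactone with the facial sense known for cyclic enones, which gives (S)-2.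

**Route**

Step 1
Reactants: 1 5,6-dihydro-2H-pyran-2-one
Product: 2 (S)-4-(prop-1-en-2-yl)tetrahydro-2H-pyran-2-one
Conditions: CH2=C(CH3)BF3K (1.5 equiv), [Rh(cod)2]BF4 (3 mol %), (S)-BINAP (3.3 mol %), toluene/H2O (10:1), 100 °C
Reagents that add atoms: potassium isopropenyltrifluoroborate, CC(=C)[B-](F)(F)F.[K+]
Why: Rhodium/BINAP-catalysed asymmetric conjugate addition of an alkenyltrifluoroborate (Hayashi–Miyaura type) to the unsaturated lactone; the (S)-BINAP complex should deliver the isopropenyl group to one enantioface and so set the future C5 stereocentre.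

Step 2
Reactants: 2 (S)-4-(prop-1-en-2-yl)tetrahydro-2H-pyran-2-one
Product: 4 (R)-3,3-dimethyl-4-(prop-1-en-2-yl)tetrahydro-2H-pyran-2-one, via trans-3-methyl lactone 3 (not isolated)
Conditions: LiN(i-Pr)2 (1.1 equiv), THF, −78 °C, then MeI; LiN(i-Pr)2 (1.2 equiv), −78 °C, then MeI, −78 → 0 °C
Reagents that add atoms: iodomethane, CI
Why: Two successive lithium-enolate methylations α to the lactone carbonyl should build the gem-dimethyl carbon (future C4); the first methyl enters trans to the isopropenyl group, the second removes that centre, and the non-enolisable neighbouring stereocentre is untouched.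

Step 3
Reactants: 4 (R)-3,3-dimethyl-4-(prop-1-en-2-yl)tetrahydro-2H-pyran-2-one
Product: 5 (R)-6-hydroxy-3,3-dimethyl-4-(prop-1-en-2-yl)hexan-2-one
Conditions: MeLi (1.1 equiv), THF, −78 °C; H2O
Reagents that add atoms: methyllithium, [Li]C
Why: Single addition of MeLi to a lactone: the hindered lithium hemiketal should survive at −78 °C and collapse only on work-up to the methyl ketone (open form of the lactol), which supplies C2.

Step 4
Reactants: 5 (R)-6-hydroxy-3,3-dimethyl-4-(prop-1-en-2-yl)hexan-2-one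
Product: 6 (R)-4,4-dimethyl-5-oxo-3-(prop-1-en-2-yl)hexanal
Conditions: TEMPO (10 mol %), PhI(OAc)2 (1.1 equiv), CH2Cl2, 20 °C
Reagents that add atoms: none
Why: Oxoammonium-catalysed (TEMPO/PhI(OAc)2) oxidation of the primary alcohol should stop at the aldehyde and leave the alkene and the ketone alone.

Step 5
Reactants: 6 (R)-4,4-dimethyl-5-oxo-3-(prop-1-en-2-yl)hexanal
Product: 7 (R)-3,3-dimethyl-4-(prop-1-en-2-yl)hept-6-en-2-one
Conditions: Ph3PCH3Br, KOt-Bu, THF, 0 °C; then 6, −78 → 0 °C
Reagents that add atoms: methyltriphenylphosphonium bromide, C[P+](c1ccccc1)(c1ccccc1)c1ccccc1.[Br-]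
Why: Wittig methylenation is chemoselective for the aldehyde over the neopentyl methyl ketone and should turn the CH2CHO arm into the allyl group needed later for ring B.

Step 6
Reactants: 7 (R)-3,3-dimethyl-4-(prop-1-en-2-yl)hept-6-en-2-one; 8 ethyl 3-(2-methyl-1,3-dioxolan-2-yl)propanoate
Product: 9 (R)-6,6-dimethyl-1-(2-methyl-1,3-dioxolan-2-yl)-7-(prop-1-en-2-yl)dec-9-ene-3,5-dione
Conditions: NaH (2.5 equiv), DME, 70 °C; AcOH
Reagents that add atoms: none
Why: Crossed Claisen condensation: ketone 7 can enolise only at its methyl group (C2) because C4 is quaternary, and its sodium enolate should be acylated by ester 8 to give the β-diketone, drained from the equilibrium as its sodium salt.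

Step 7
Reactants: 9 (R)-6,6-dimethyl-1-(2-methyl-1,3-dioxolan-2-yl)-7-(prop-1-en-2-yl)dec-9-ene-3,5-dione
Product: 11 (3S,4S)-2,2,4-trimethyl-4-[3-(2-methyl-1,3-dioxolan-2-yl)propanoyl]-3-(prop-2-en-1-yl)cyclohexan-1-one, via cyclobutanol photoadduct 10 (not isolated)
Conditions: hν (300 nm), degassed cyclohexane (0.01 M), 20 °C
Reagents that add atoms: none
Why: Excitation of the hydrogen-bonded enol of 9 (O=C3–C2=C9–OH) gives a triplet enone whose α-carbon C2 bonds to the CH2 terminus C1 of the isopropenyl group in a 6-endo-trig closure of ring A, and the resulting 1,4-biradical (tertiary C10, hydroxyalkyl C9) collapses by 1,4-radical recombination to the four-membered ring of the crossed adduct 10, whose strained β-hydroxy ketone opens at once by retro-aldol cleavage of C2–C9 to the 1,5-diketone 11. The closest known reaction type is the intramolecular de Mayo reaction of enolised 1,3-diketones that carry the alkene on an acyl branch. The only new stereocentre that survives is quaternary C10, and it is controlled by C5: the biradical collapses on the face of ring A anti to the C5 allyl group, which then lies over the bare C1 bridge instead of under the fully substituted C9 bridge, so the C9 acyl group ends trans to the allyl group as the trans ring fusion demands, while C2 and C9 lose their stereogenicity in the fragmentation. The step needs crossed and not straight regiochemistry: the methyl group on C10 and the C3 carbonyl inside the forming ring both disfavour five-membered closure onto C10 and direct C2 to the free CH2 terminus, which also leaves the more stable tertiary radical. It also needs the isopropenyl and not the allyl alkene to react, which the shorter three-atom tether and the 1,1-disubstitution secure. A biradical reached through the other enol tautomer could close only to a much more strained bicyclo[2.2.0]hexane and is expected to fall back to 9, and quaternary C4 leaves C2 as the one enolisable position between the carbonyls.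

Step 8
Reactants: 11 (3S,4S)-2,2,4-trimethyl-4-[3-(2-methyl-1,3-dioxolan-2-yl)propanoyl]-3-(prop-2-en-1-yl)cyclohexan-1-one
Product: 12 1-[(1S,2S,4S)-4-hydroxy-1,3,3-trimethyl-2-(prop-2-en-1-yl)cyclohexyl]-3-(2-methyl-1,3-dioxolan-2-yl)propan-1-one
Conditions: NaBH4, MeOH/CH2Cl2, −40 °C
Reagents that add atoms: none
Why: The cyclohexanone carbonyl (C3) should be reduced much faster than the acyclic ketone flanked by quaternary C10, and axial hydride delivery from the α face, which carries only axial hydrogens at C1 and C5, should give the equatorial 3β-alcohol (3S), as in 4,4-dimethyl-3-keto terpenoids.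

Step 9
Reactants: 12 1-[(1S,2S,4S)-4-hydroxy-1,3,3-trimethyl-2-(prop-2-en-1-yl)cyclohexyl]-3-(2-methyl-1,3-dioxolan-2-yl)propan-1-one
Product: 13 1-[(1S,2S,4S)-4-(tert-butyldimethylsilyloxy)-1,3,3-trimethyl-2-(prop-2-en-1-yl)cyclohexyl]-3-(2-methyl-1,3-dioxolan-2-yl)propan-1-one
Conditions: TBSOTf, 2,6-lutidine, CH2Cl2, −78 → 0 °C
Reagents that add atoms: tert-butyldimethylsilyl trifluoromethanesulfonate, CC(C)(C)[Si](C)(C)OS(=O)(=O)C(F)(F)F
Why: Silylation of the hindered secondary alcohol with the silyl triflate; the ketone and the dioxolane should be inert to TBSOTf/2,6-lutidine at low temperature.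

Step 10
Reactants: 13 1-[(1S,2S,4S)-4-(tert-butyldimethylsilyloxy)-1,3,3-trimethyl-2-(prop-2-en-1-yl)cyclohexyl]-3-(2-methyl-1,3-dioxolan-2-yl)propan-1-one
Product: 14 (3R)-3-[(1S,2S,4S)-4-(tert-butyldimethylsilyloxy)-1,3,3-trimethyl-2-(prop-2-en-1-yl)cyclohexyl]-2-methyl-5-(2-methyl-1,3-dioxolan-2-yl)pent-1-en-3-ol
Conditions: CH2=C(CH3)MgBr, CeCl3 (anhydrous), THF, −78 → 0 °C; H2O
Reagents that add atoms: isopropenylmagnesium bromide, CC(=C)[Mg]Br
Why: Organocerium (Imamoto) 1,2-addition suppresses enolisation of the hindered ketone; C9 should be set under Felkin–Anh control, the nucleophile entering anti to the C10–C5 bond with the side chain turned away from the C5 allyl group (no syn-pentane contact), which places O, isopropenyl and side chain as at C9 of the target (9R).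

Step 11
Reactants: 14 (3R)-3-[(1S,2S,4S)-4-(tert-butyldimethylsilyloxy)-1,3,3-trimethyl-2-(prop-2-en-1-yl)cyclohexyl]-2-methyl-5-(2-methyl-1,3-dioxolan-2-yl)pent-1-en-3-ol
Product: 15 (3R)-3-[(1S,2S,4S)-4-(tert-butyldimethylsilyloxy)-1,3,3-trimethyl-2-(prop-2-en-1-yl)cyclohexyl]-2-methyl-5-(2-methyl-1,3-dioxolan-2-yl)pent-1-en-3-yl benzoate
Conditions: KN(SiMe3)2, THF, −78 °C; BzCl, −78 → 0 °C
Reagents that add atoms: benzoyl chloride, O=C(Cl)c1ccccc1
Why: O-acylation of the potassium alkoxide with benzoyl chloride is the standard way to esterify a hindered tertiary alcohol and installs the C9 benzoate before the ring-B allylic system exists.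

Step 12
Reactants: 15 (3R)-3-[(1S,2S,4S)-4-(tert-butyldimethylsilyloxy)-1,3,3-trimethyl-2-(prop-2-en-1-yl)cyclohexyl]-2-methyl-5-(2-methyl-1,3-dioxolan-2-yl)pent-1-en-3-yl benzoate
Product: 16 (3S,5S,9R,10S)-3β-(tert-butyldimethylsilyloxy)-13,13-(ethylenedioxy)-14,15-dinorlabd-7-en-9α-yl benzoate
Conditions: second-generation Grubbs catalyst (10 mol %), toluene, 80 °C
Reagents that add atoms: none
Why: Ring-closing metathesis between the allyl group and the 1,1-disubstituted isopropenyl group should close ring B as a six-membered ring with the trisubstituted C7=C8 alkene and expel ethene; the trans ring fusion follows from the C5 and C10 centres already in place.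

Step 13
Reactants: 16 (3S,5S,9R,10S)-3β-(tert-butyldimethylsilyloxy)-13,13-(ethylenedioxy)-14,15-dinorlabd-7-en-9α-yl benzoate
Product: 17 (3S,5S,9R,10S)-3β-(tert-butyldimethylsilyloxy)-13-oxo-14,15-dinorlabd-7-en-9α-yl benzoate
Conditions: PPTS, acetone/H2O (10:1), 45 °C
Reagents that add atoms: water, O
Why: Mild acid-catalysed hydrolysis of the dioxolane should free the C13 methyl ketone, while the hindered TBS ether and the tertiary allylic benzoate tolerate PPTS in wet acetone.

Step 14
Reactants: 18 diethylphosphonoacetic acid; 19 2-(trimethylsilyl)ethanol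
Product: 20 2-(trimethylsilyl)ethyl (diethoxyphosphoryl)acetate
Conditions: DCC, DMAP (cat.), CH2Cl2, 0 → 20 °C
Reagents that add atoms: none
Why: Steglich esterification (DCC/DMAP) should give the olefination reagent with a fluoride-labile ester.

Step 15
Reactants: 17 (3S,5S,9R,10S)-3β-(tert-butyldimethylsilyloxy)-13-oxo-14,15-dinorlabd-7-en-9α-yl benzoate; 20 2-(trimethylsilyl)ethyl (diethoxyphosphoryl)acetate
Product: 21 2-(trimethylsilyl)ethyl (3S,5S,9R,10S,13E)-9α-benzoyloxy-3β-(tert-butyldimethylsilyloxy)labda-7,13-dien-15-oate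
Conditions: 20, NaH, THF, 0 °C; then 17, 20 → 50 °C
Reagents that add atoms: none
Why: Horner–Wadsworth–Emmons olefination of the methyl ketone with the preformed sodium phosphonate should give the trisubstituted enoate with the E isomer favoured (ester trans to the larger CH2 chain), the minor Z isomer being removed by chromatography; no free base is left that could attack the benzoate.

Step 16
Reactants: 21 2-(trimethylsilyl)ethyl (3S,5S,9R,10S,13E)-9α-benzoyloxy-3β-(tert-butyldimethylsilyloxy)labda-7,13-dien-15-oate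
Product: 22 (3S,5S,9R,10S,13E)-9α-benzoyloxy-3β-hydroxylabda-7,13-dien-15-oic acid
Conditions: Bu4NF (5 equiv), THF, 0 → 45 °C; H2O (pH 5)
Reagents that add atoms: none
Why: Fluoride should cleave both silicon-based groups in one operation, the TBS ether by attack at silicon and the 2-(trimethylsilyl)ethyl ester by β-elimination to ethene, while the tertiary benzoate and both alkenes are untouched.

**Compound list**

1 | 5,6-dihydro-2H-pyran-2-one | O=C1C=CCCO1 | starting material
2 | (S)-4-(prop-1-en-2-yl)tetrahydro-2H-pyran-2-one | O=C1C[C@@H](C(C)=C)CCO1 | intermediate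
3 | (3R,4S)-3-methyl-4-(prop-1-en-2-yl)tetrahydro-2H-pyran-2-one (trans) | O=C1[C@H](C)[C@@H](C(C)=C)CCO1 | intermediate (not isolated)
4 | (R)-3,3-dimethyl-4-(prop-1-en-2-yl)tetrahydro-2H-pyran-2-one | O=C1C(C)(C)[C@@H](C(C)=C)CCO1 | intermediate
5 | (R)-6-hydroxy-3,3-dimethyl-4-(prop-1-en-2-yl)hexan-2-one (open form of the lactol) | CC(=O)C(C)(C)[C@@H](C(C)=C)CCO | intermediate
6 | (R)-4,4-dimethyl-5-oxo-3-(prop-1-en-2-yl)hexanal | CC(=O)C(C)(C)[C@@H](C(C)=C)CC=O | intermediate
7 | (R)-3,3-dimethyl-4-(prop-1-en-2-yl)hept-6-en-2-one | CC(=O)C(C)(C)[C@@H](C(C)=C)CC=C | intermediate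
8 | ethyl 3-(2-methyl-1,3-dioxolan-2-yl)propanoate | CCOC(=O)CCC1(C)OCCO1 | starting material
9 | (R)-6,6-dimethyl-1-(2-methyl-1,3-dioxolan-2-yl)-7-(prop-1-en-2-yl)dec-9-ene-3,5-dione | C=CC[C@H](C(C)=C)C(C)(C)C(=O)CC(=O)CCC1(C)OCCO1 | intermediate
10 | 4-allyl-6-hydroxy-3,3,5-trimethyl-6-[2-(2-methyl-1,3-dioxolan-2-yl)ethyl]bicyclo[3.1.1]heptan-2-one (allyl anti to the hydroxylated bridge; hydroxyl syn to the three-carbon bridge) | C=CC[C@H]1C(C)(C)C(=O)[C@H]2C[C@]1(C)[C@]2(O)CCC3(C)OCCO3 | intermediate (not isolated)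
11 | (3S,4S)-2,2,4-trimethyl-4-[3-(2-methyl-1,3-dioxolan-2-yl)propanoyl]-3-(prop-2-en-1-yl)cyclohexan-1-one | O=C1CC[C@](C)(C(=O)CCC2(C)OCCO2)[C@@H](CC=C)C1(C)C | intermediate
12 | 1-[(1S,2S,4S)-4-hydroxy-1,3,3-trimethyl-2-(prop-2-en-1-yl)cyclohexyl]-3-(2-methyl-1,3-dioxolan-2-yl)propan-1-one | O[C@H]1CC[C@](C)(C(=O)CCC2(C)OCCO2)[C@@H](CC=C)C1(C)C | intermediate
13 | 1-[(1S,2S,4S)-4-(tert-butyldimethylsilyloxy)-1,3,3-trimethyl-2-(prop-2-en-1-yl)cyclohexyl]-3-(2-methyl-1,3-dioxolan-2-yl)propan-1-one | CC(C)(C)[Si](C)(C)O[C@H]1CC[C@](C)(C(=O)CCC2(C)OCCO2)[C@@H](CC=C)C1(C)C | intermediate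
14 | (3R)-3-[(1S,2S,4S)-4-(tert-butyldimethylsilyloxy)-1,3,3-trimethyl-2-(prop-2-en-1-yl)cyclohexyl]-2-methyl-5-(2-methyl-1,3-dioxolan-2-yl)pent-1-en-3-ol | CC(C)(C)[Si](C)(C)O[C@H]1CC[C@](C)([C@](O)(C(C)=C)CCC2(C)OCCO2)[C@@H](CC=C)C1(C)C | intermediate
15 | (3R)-3-[(1S,2S,4S)-4-(tert-butyldimethylsilyloxy)-1,3,3-trimethyl-2-(prop-2-en-1-yl)cyclohexyl]-2-methyl-5-(2-methyl-1,3-dioxolan-2-yl)pent-1-en-3-yl benzoate | CC(C)(C)[Si](C)(C)O[C@H]1CC[C@](C)([C@](OC(=O)c2ccccc2)(C(C)=C)CCC3(C)OCCO3)[C@@H](CC=C)C1(C)C | intermediate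
16 | (3S,5S,9R,10S)-3β-(tert-butyldimethylsilyloxy)-13,13-(ethylenedioxy)-14,15-dinorlabd-7-en-9α-yl benzoate (5α-H, 10β-methyl) | CC1=CC[C@H]2C(C)(C)[C@@H](O[Si](C)(C)C(C)(C)C)CC[C@]2(C)[C@]1(CCC3(C)OCCO3)OC(=O)c1ccccc1 | intermediate
17 | (3S,5S,9R,10S)-3β-(tert-butyldimethylsilyloxy)-13-oxo-14,15-dinorlabd-7-en-9α-yl benzoate | CC1=CC[C@H]2C(C)(C)[C@@H](O[Si](C)(C)C(C)(C)C)CC[C@]2(C)[C@]1(CCC(C)=O)OC(=O)c1ccccc1 | intermediate
18 | diethylphosphonoacetic acid | CCOP(=O)(OCC)CC(=O)O | starting material
19 | 2-(trimethylsilyl)ethanol | C[Si](C)(C)CCO | starting material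
20 | 2-(trimethylsilyl)ethyl (diethoxyphosphoryl)acetate | CCOP(=O)(OCC)CC(=O)OCC[Si](C)(C)C | intermediate
21 | 2-(trimethylsilyl)ethyl (3S,5S,9R,10S,13E)-9α-benzoyloxy-3β-(tert-butyldimethylsilyloxy)labda-7,13-dien-15-oate | CC1=CC[C@H]2C(C)(C)[C@@H](O[Si](C)(C)C(C)(C)C)CC[C@]2(C)[C@]1(CC/C(C)=C/C(=O)OCC[Si](C)(C)C)OC(=O)c1ccccc1 | intermediate
22 | (3S,5S,9R,10S,13E)-9α-benzoyloxy-3β-hydroxylabda-7,13-dien-15-oic acid (CNP0288577.1) | CC1=CC[C@H]2C(C)(C)[C@@H](O)CC[C@]2(C)[C@]1(CC/C(C)=C/C(=O)O)OC(=O)c1ccccc1 | target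

**Step count**

Total steps: 16. Longest linear sequence: 15 (steps 1–13, 15 and 16; step 14 is a one-step side branch).

**Steps most likely to fail**

Step 7. The 1,4-biradical may partition badly: first bonding at C10 instead of C1 (straight mode), closure through the other enol tautomer, capture by the allyl alkene, or collapse on the wrong face of ring A would all erode the crossed adduct. The fallback sets out from 9 and fixes the enol on the C9 side before irradiation. O-acetylation (AcCl, pyridine, CH2Cl2, 0 °C) at the oxygen remote from quaternary C4 should give the (3Z,7R)-β-acetoxy enone F1. Irradiation of this enol acetate (Pyrex, MeCN) can place the second radical only on C9 and should give the isolable cyclobutyl acetate F2. Methanolysis (K2CO3, MeOH, 0 °C) then releases the cyclobutanolate, whose retro-aldol cleavage of C2–C9 comes back to the route at 11.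

Step 10. Facial selectivity in the addition may be poor if the side chain, not the nucleophile, takes the open position anti to C5, and the basic reagent may enolise the hindered ketone. The fallback sets out from 13 and delivers C8 intramolecularly, so that the side chain is free to take that open position. Oxidative cleavage of the allyl group (OsO4 cat., NaIO4, 2,6-lutidine, dioxane/H2O) should give the aldehyde F3. Stork–Zhao-type olefination with Ph3P=C(CH3)I (from ethyltriphenylphosphonium iodide, n-BuLi, I2, then NaN(SiMe3)2, THF, −78 °C) should give the (Z)-iodoalkene F4. Nozaki–Hiyama–Kishi closure onto the C9 ketone (CrCl2, NiCl2 cat., DMSO, 20 °C) forms ring B and the tertiary allylic alcohol F5 in one step. Benzoylation (KN(SiMe3)2, BzCl, THF) comes back to the route at 16.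

Step 6. Self-condensation of the enolisable ester 8 and proton transfer from the product to the hindered enolate may stop the acylation at low conversion. The fallback replaces the Claisen condensation by aldol addition and oxidation. Reduction of 8 (i-Bu2AlH, CH2Cl2, −78 °C) should give the aldehyde F6. Its addition to the lithium enolate of 7 (LiN(i-Pr)2, THF, −78 °C) should give the β-hydroxy ketone F7 as a mixture of carbinol epimers. Oxidation with Dess–Martin periodinane (NaHCO3, CH2Cl2) comes back to the route at 9.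

**Further compounds**

F1 | step 7 | (3Z,7R)-6,6-dimethyl-1-(2-methyl-1,3-dioxolan-2-yl)-5-oxo-7-(prop-1-en-2-yl)deca-3,9-dien-3-yl acetate | C=CC[C@H](C(C)=C)C(C)(C)C(=O)/C=C(/CCC1(C)OCCO1)OC(C)=O
F2 | step 7 | 4-allyl-3,3,5-trimethyl-6-[2-(2-methyl-1,3-dioxolan-2-yl)ethyl]-2-oxobicyclo[3.1.1]heptan-6-yl acetate (acetate of 10) | C=CC[C@H]1C(C)(C)C(=O)[C@H]2C[C@]1(C)[C@]2(OC(C)=O)CCC3(C)OCCO3
F3 | step 10 | 1-[(1S,2S,4S)-4-(tert-butyldimethylsilyloxy)-1,3,3-trimethyl-2-(2-oxoethyl)cyclohexyl]-3-(2-methyl-1,3-dioxolan-2-yl)propan-1-one | CC(C)(C)[Si](C)(C)O[C@H]1CC[C@](C)(C(=O)CCC2(C)OCCO2)[C@@H](CC=O)C1(C)C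
F4 | step 10 | 1-[(1S,2S,4S)-4-(tert-butyldimethylsilyloxy)-2-[(2Z)-3-iodobut-2-en-1-yl]-1,3,3-trimethylcyclohexyl]-3-(2-methyl-1,3-dioxolan-2-yl)propan-1-one | CC(C)(C)[Si](C)(C)O[C@H]1CC[C@](C)(C(=O)CCC2(C)OCCO2)[C@@H](C/C=C(/C)I)C1(C)C
F5 | step 10 | (3S,5S,9R,10S)-3β-(tert-butyldimethylsilyloxy)-13,13-(ethylenedioxy)-14,15-dinorlabd-7-en-9α-ol | CC1=CC[C@H]2C(C)(C)[C@@H](O[Si](C)(C)C(C)(C)C)CC[C@]2(C)[C@]1(CCC3(C)OCCO3)O
F6 | step 6 | 3-(2-methyl-1,3-dioxolan-2-yl)propanal | O=CCCC1(C)OCCO1
F7 | step 6 | (7R)-3-hydroxy-6,6-dimethyl-1-(2-methyl-1,3-dioxolan-2-yl)-7-(prop-1-en-2-yl)dec-9-en-5-one (both C3 epimers) | C=CC[C@H](C(C)=C)C(C)(C)C(=O)CC(O)CCC1(C)OCCO1
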